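The route rests on cutting the trans-diarylchroman across C3'–C4' and O1'–C2'. C4' is benzylic to two rings and lies ortho to O1' through C4a'–C8a' of benzo ring A', so this unit can be generated as an o-quinone methide. One amine-catalysed annulation with an arylacetaldehyde then makes both bonds, closes the pyran ring as its lactol and sets C3' and C4'. Its precursor is an o-hydroxybenzhydrol in which the benzyl-protected central ring, already carrying the (3R)-isoflavan built by auxiliary-controlled benzylation, is joined through CH(OH) to a 4-benzyloxy-2-hydroxyphenyl ring; it is assembled by adding an aryllithium to the free salicylaldehyde, so no acid-labile phenol protection has to be removed.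

Key step: step 16

Assumption: primed locants denote the diarylchroman and unprimed ones the isoflavan; read from the SMILES the target is 3R (isoflavan) and 3'R,4'S (chroman, trans), and the catalyst enantiomer is assigned from the standard face-shielding model of prolinol silyl ether enamines.

Step 1
Reactants: 1 5-bromo-2-hydroxy-4-methoxybenzaldehyde
Product: 2 2-(benzyloxy)-5-bromo-4-methoxybenzaldehyde
Conditions: BnBr, K2CO3, DMF, 50 °C
Reagents that add atoms: benzyl bromide, BrCc1ccccc1
Why: Williamson etherification of the phenoxide masks the future central-ring phenol as a benzyl ether, which should survive every later basic, hydridic and Lewis-acidic step and is removed at the end by hydrogenolysis.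

Step 2
Reactants: 2 2-(benzyloxy)-5-bromo-4-methoxybenzaldehyde
Product: 3 1-(benzyloxy)-4-bromo-5-methoxy-2-(2-methoxyethenyl)benzene (E/Z mixture)
Conditions: Ph3P(CH2OMe)Cl, KOtBu, THF, 0 °C → rt
Reagents that add atoms: (methoxymethyl)triphenylphosphonium chloride, [Cl-].COC[P+](c1ccccc1)(c1ccccc1)c1ccccc1
Why: Wittig olefination with the methoxymethylene ylide adds the one carbon needed for the arylacetic acid, and the enol-ether geometry is irrelevant because both isomers hydrolyse to the same aldehyde.

Step 3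
Reactants: 3 1-(benzyloxy)-4-bromo-5-methoxy-2-(2-methoxyethenyl)benzene
Product: 5 2-[2-(benzyloxy)-5-bromo-4-methoxyphenyl]acetic acid, via arylacetaldehyde 4 (not isolated)
Conditions: 2 M HCl, THF, 40 °C; then NaH2PO4/Na2HPO4 (pH 4), t-BuOH, 2-methyl-2-butene, NaClO2, 0 °C → rt
Reagents that add atoms: water, O; sodium chlorite, [Na+].[O-]Cl=O
Why: Acid hydrolysis of the enol ether followed in the same flask by Pinnick oxidation takes the self-condensation-prone arylacetaldehyde straight to the acid, the alkene scavenger keeping hypochlorous acid away from the electron-rich ring.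

Step 4
Reactants: 5 2-[2-(benzyloxy)-5-bromo-4-methoxyphenyl]acetic acid
Product: 7 (4R)-4-benzyl-3-{2-[2-(benzyloxy)-5-bromo-4-methoxyphenyl]acetyl}-1,3-oxazolidin-2-one, via mixed pivalic anhydride 6 (not isolated)
Conditions: PivCl, Et3N, THF, −20 °C; then LiCl, (R)-4-benzyl-2-oxazolidinone, rt
Reagents that add atoms: (R)-4-benzyl-1,3-oxazolidin-2-one, O=C1N[C@H](Cc2ccccc2)CO1; pivaloyl chloride, CC(C)(C)C(Cl)=O (its atoms stay in 6 only)
Why: N-acylation of the oxazolidinone through the mixed anhydride with lithium chloride activation is the standard mild entry to arylacetyl imides and avoids the ketene formation that an acid chloride would risk.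

Step 5
Reactants: 8 4-(benzyloxy)-2-hydroxybenzaldehyde
Product: 9 4-(benzyloxy)-2-(methoxymethoxy)benzaldehyde
Conditions: MOMCl, i-Pr2NEt, CH2Cl2, 0 °C → rt
Reagents that add atoms: chloromethyl methyl ether, COCCl
Why: O-alkylation of the phenol gives a MOM acetal that is orthogonal to the benzyl ether and stable to the hydride, bromination and enolate conditions that follow.

Step 6
Reactants: 9 4-(benzyloxy)-2-(methoxymethoxy)benzaldehyde
Product: 10 [4-(benzyloxy)-2-(methoxymethoxy)phenyl]methanol
Conditions: NaBH4, MeOH/THF, 0 °C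
Reagents that add atoms: none
Why: Borohydride reduction of the aryl aldehyde to the benzylic alcohol is chemoselective and leaves both ethers untouched.

Step 7
Reactants: 10 [4-(benzyloxy)-2-(methoxymethoxy)phenyl]methanol
Product: 11 4-(benzyloxy)-1-(bromomethyl)-2-(methoxymethoxy)benzene
Conditions: PPh3, CBr4, CH2Cl2, 0 °C; used at once
Reagents that add atoms: carbon tetrabromide, BrC(Br)(Br)Br
Why: Appel bromination runs under neutral conditions, so neither the MOM acetal nor the ionisation-prone dialkoxybenzyl bromide is exposed to HBr.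

Step 8
Reactants: 7 (4R)-4-benzyl-3-{2-[2-(benzyloxy)-5-bromo-4-methoxyphenyl]acetyl}-1,3-oxazolidin-2-one; 11 4-(benzyloxy)-1-(bromomethyl)-2-(methoxymethoxy)benzene
Product: 13 (4R)-4-benzyl-3-{(2R)-2-[2-(benzyloxy)-5-bromo-4-methoxyphenyl]-3-[4-(benzyloxy)-2-(methoxymethoxy)phenyl]propanoyl}-1,3-oxazolidin-2-one, via sodium enolate 12 (not isolated)
Conditions: NaHMDS, THF, −78 °C; then 11, −78 → −40 °C
Reagents that add atoms: none
Why: In this Evans alkylation the chelated Z-enolate should be benzylated on the face opposite the C4 benzyl group of the (R)-auxiliary, which sets the future isoflavan C3 as R.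

Step 9
Reactants: 13 (4R)-4-benzyl-3-{(2R)-2-[2-(benzyloxy)-5-bromo-4-methoxyphenyl]-3-[4-(benzyloxy)-2-(methoxymethoxy)phenyl]propanoyl}-1,3-oxazolidin-2-one
Product: 15 5-(benzyloxy)-2-{(2R)-2-[2-(benzyloxy)-5-bromo-4-methoxyphenyl]-3-hydroxypropyl}phenol, via MOM ether alcohol 14 (not isolated)
Conditions: LiBH4, MeOH (1 equiv), THF, 0 °C; then HCl, MeOH, 45 °C
Reagents that add atoms: none
Why: Reductive cleavage of the imide by lithium borohydride gives the primary alcohol without touching the α-stereocentre, and the methanolic acid used for the quench then removes the MOM acetal while the benzyl ethers and the aryl bromide persist.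

Step 10
Reactants: 15 5-(benzyloxy)-2-{(2R)-2-[2-(benzyloxy)-5-bromo-4-methoxyphenyl]-3-hydroxypropyl}phenol
Product: 16 (3R)-7-(benzyloxy)-3-[2-(benzyloxy)-5-bromo-4-methoxyphenyl]chromane
Conditions: PPh3, DIAD, THF, 0 °C → rt
Reagents that add atoms: none
Why: Intramolecular Mitsunobu etherification (6-exo-tet) joins the phenol oxygen to the activated primary carbon, and the stereocentre is not a reacting atom, so it stays R.

Step 11
Reactants: 16 (3R)-7-(benzyloxy)-3-[2-(benzyloxy)-5-bromo-4-methoxyphenyl]chromane; 8 4-(benzyloxy)-2-hydroxybenzaldehyde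
Product: 19 {4-(benzyloxy)-5-[(3R)-7-(benzyloxy)chroman-3-yl]-2-methoxyphenyl}[4-(benzyloxy)-2-hydroxyphenyl]methanol (both carbinol epimers), via aryllithium 17 (not isolated), via sodium phenolate 18 (not isolated)
Conditions: 16, n-BuLi, THF, −78 °C; 8, NaH, THF, 0 °C (separate flask); combine, −78 → 0 °C; H2O quench
Reagents that add atoms: none
Why: Bromine–lithium exchange followed by 1,2-addition of the aryllithium to the salicylaldehyde, whose phenol is masked only as its sodium salt, should give the o-hydroxybenzhydrol directly, the new carbinol centre being irrelevant because it becomes sp2 in step 16.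

Step 12
Reactants: 20 2,6-dimethoxyphenol
Product: 21 2-(benzyloxy)-1,3-dimethoxybenzene
Conditions: BnBr, K2CO3, DMF, 60 °C
Reagents that add atoms: benzyl bromide, BrCc1ccccc1
Why: Williamson etherification protects the phenol and at the same time redirects electrophilic substitution away from the position para to that oxygen.

Step 13
Reactants: 21 2-(benzyloxy)-1,3-dimethoxybenzene
Product: 22 3-(benzyloxy)-1-bromo-2,4-dimethoxybenzene
Conditions: NBS, MeCN, 0 °C → rt
Reagents that add atoms: N-bromosuccinimide, O=C1CCC(=O)N1Br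
Why: Electrophilic aromatic bromination of a 1,2,3-trialkoxybenzene occurs at C4, ortho and para to the two conjugating methoxy groups, because the flanked central alkoxy group is twisted out of conjugation.

Step 14
Reactants: 22 3-(benzyloxy)-1-bromo-2,4-dimethoxybenzene
Product: 24 2-[3-(benzyloxy)-2,4-dimethoxyphenyl]ethan-1-ol, via aryllithium 23 (not isolated)
Conditions: n-BuLi, THF, −78 °C; then ethylene oxide, −78 °C → rt; H2O quench
Reagents that add atoms: ethylene oxide, C1CO1
Why: Bromine–lithium exchange and SN2 opening of the unhindered epoxide by the aryllithium install the two-carbon chain at the alcohol oxidation level.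

Step 15
Reactants: 24 2-[3-(benzyloxy)-2,4-dimethoxyphenyl]ethan-1-ol
Product: 25 2-[3-(benzyloxy)-2,4-dimethoxyphenyl]acetaldehyde
Conditions: DMP, CH2Cl2, 0 °C → rt; used directly
Reagents that add atoms: none
Why: Dess–Martin oxidation stops at the aldehyde under near-neutral conditions, which limits enolisation and self-condensation of the arylacetaldehyde.

Step 16
Reactants: 19 {4-(benzyloxy)-5-[(3R)-7-(benzyloxy)chroman-3-yl]-2-methoxyphenyl}[4-(benzyloxy)-2-hydroxyphenyl]methanol; 25 2-[3-(benzyloxy)-2,4-dimethoxyphenyl]acetaldehyde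
Product: 28 (3R,4S)-7-(benzyloxy)-4-{4-(benzyloxy)-5-[(3R)-7-(benzyloxy)chroman-3-yl]-2-methoxyphenyl}-3-[3-(benzyloxy)-2,4-dimethoxyphenyl]chroman-2-ol (anomeric mixture), via o-quinone methide 26 (not isolated), via catalyst enamine 27 (not isolated)
Conditions: (R)-α,α-diphenylprolinol trimethylsilyl ether (20 mol%), PhCO2H (20 mol%), CHCl3, 0 °C → rt
Reagents that add atoms: none
Why: Benzoic acid promotes loss of water from 19 to the o-quinone methide 26, which the 2,4-dioxygenated central ring and the 7'-benzyloxy group stabilise, while 25 condenses with the amine to the E-enamine 27. The enamine α-carbon adds to the exocyclic methide carbon (C3'–C4', re-aromatising ring A'), the freed phenol closes on the iminium carbon (O1'–C2', 6-exo-trig) and hydrolysis of the aminal returns the catalyst and the lactol; the closest known reaction type is the secondary-amine-catalysed formal [4+2] annulation of aldehydes with o-quinone methides generated in situ from o-hydroxybenzhydrols, which gives trans-3,4-disubstituted chroman-2-ols. C3' is controlled by the catalyst, whose diphenyl(silyloxy)methyl group blocks one face of the s-trans enamine, and by the usual model the (R)-catalyst should expose the face that leads to 3'R. C4' is controlled by the relative approach of the partners, the anti (open) arrangement placing the two aryl groups trans (4'S), which is also the more stable lactol, so any equilibration through the open hydroxy aldehyde should work in the same direction. The step needs C-alkylation by the enamine to outrun arene or phenol alkylation by the methide and needs catalyst rather than substrate control; the first is secured by the much higher nucleophilicity of the enamine and by benzylation of every other phenol, the second by the remoteness of the isoflavan centre. As a cyclic hemiacetal the product holds its α-aryl aldehyde in a non-enolisable form, which protects C3' up to the reduction.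

Step 17
Reactants: 28 (3R,4S)-7-(benzyloxy)-4-{4-(benzyloxy)-5-[(3R)-7-(benzyloxy)chroman-3-yl]-2-methoxyphenyl}-3-[3-(benzyloxy)-2,4-dimethoxyphenyl]chroman-2-ol
Product: 29 (3R,4S)-7-(benzyloxy)-4-{4-(benzyloxy)-5-[(3R)-7-(benzyloxy)chroman-3-yl]-2-methoxyphenyl}-3-[3-(benzyloxy)-2,4-dimethoxyphenyl]chromane
Conditions: Et3SiH, BF3·OEt2, CH2Cl2, −78 → −30 °C
Reagents that add atoms: none
Why: In this ionic hydrogenation boron trifluoride ionises the lactol to the cyclic aryloxocarbenium ion, which triethylsilane reduces at C2', a carbon that becomes CH2, so C3' and C4' are not involved.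

Step 18
Reactants: 29 (3R,4S)-7-(benzyloxy)-4-{4-(benzyloxy)-5-[(3R)-7-(benzyloxy)chroman-3-yl]-2-methoxyphenyl}-3-[3-(benzyloxy)-2,4-dimethoxyphenyl]chromane
Product: 30 (3R,4S)-4-{4-hydroxy-5-[(3R)-7-hydroxychroman-3-yl]-2-methoxyphenyl}-3-(3-hydroxy-2,4-dimethoxyphenyl)chroman-7-ol (CNP0202416.1)
Conditions: H2 (1 atm), 10% Pd/C, EtOAc/MeOH, rt
Reagents that add atoms: none
Why: Catalytic hydrogenolysis should remove all four aryl benzyl ethers as toluene, and none of the three stereocentres carries a benzylic C–O bond that could be cleaved.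

Compound list
1 | 5-bromo-2-hydroxy-4-methoxybenzaldehyde | COc1cc(O)c(C=O)cc1Br | starting material
2 | 2-(benzyloxy)-5-bromo-4-methoxybenzaldehyde | COc1cc(OCc2ccccc2)c(C=O)cc1Br | intermediate
3 | 1-(benzyloxy)-4-bromo-5-methoxy-2-(2-methoxyethenyl)benzene (E/Z mixture) | COC=Cc1cc(Br)c(OC)cc1OCc1ccccc1 | intermediate
4 | 2-[2-(benzyloxy)-5-bromo-4-methoxyphenyl]acetaldehyde | O=CCc1cc(Br)c(OC)cc1OCc1ccccc1 | intermediate
5 | 2-[2-(benzyloxy)-5-bromo-4-methoxyphenyl]acetic acid | OC(=O)Cc1cc(Br)c(OC)cc1OCc1ccccc1 | intermediate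
6 | 2-[2-(benzyloxy)-5-bromo-4-methoxyphenyl]acetic pivalic anhydride | CC(C)(C)C(=O)OC(=O)Cc1cc(Br)c(OC)cc1OCc1ccccc1 | intermediate
7 | (4R)-4-benzyl-3-{2-[2-(benzyloxy)-5-bromo-4-methoxyphenyl]acetyl}-1,3-oxazolidin-2-one | O=C(Cc1cc(Br)c(OC)cc1OCc1ccccc1)N1[C@H](Cc2ccccc2)COC1=O | intermediate
8 | 4-(benzyloxy)-2-hydroxybenzaldehyde | O=Cc1ccc(OCc2ccccc2)cc1O | starting material
9 | 4-(benzyloxy)-2-(methoxymethoxy)benzaldehyde | COCOc1cc(OCc2ccccc2)ccc1C=O | intermediate
10 | [4-(benzyloxy)-2-(methoxymethoxy)phenyl]methanol | COCOc1cc(OCc2ccccc2)ccc1CO | intermediate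
11 | 4-(benzyloxy)-1-(bromomethyl)-2-(methoxymethoxy)benzene | COCOc1cc(OCc2ccccc2)ccc1CBr | intermediate
12 | sodium (Z)-enolate of 7 | [Na+].[O-]/C(=C\c1cc(Br)c(OC)cc1OCc1ccccc1)N1[C@H](Cc2ccccc2)COC1=O | intermediate
13 | (4R)-4-benzyl-3-{(2R)-2-[2-(benzyloxy)-5-bromo-4-methoxyphenyl]-3-[4-(benzyloxy)-2-(methoxymethoxy)phenyl]propanoyl}-1,3-oxazolidin-2-one | O=C([C@H](Cc1ccc(OCc2ccccc2)cc1OCOC)c1cc(Br)c(OC)cc1OCc1ccccc1)N1[C@H](Cc2ccccc2)COC1=O | intermediate
14 | (2R)-2-[2-(benzyloxy)-5-bromo-4-methoxyphenyl]-3-[4-(benzyloxy)-2-(methoxymethoxy)phenyl]propan-1-ol | OC[C@H](Cc1ccc(OCc2ccccc2)cc1OCOC)c1cc(Br)c(OC)cc1OCc1ccccc1 | intermediate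
15 | 5-(benzyloxy)-2-{(2R)-2-[2-(benzyloxy)-5-bromo-4-methoxyphenyl]-3-hydroxypropyl}phenol | OC[C@H](Cc1ccc(OCc2ccccc2)cc1O)c1cc(Br)c(OC)cc1OCc1ccccc1 | intermediate
16 | (3R)-7-(benzyloxy)-3-[2-(benzyloxy)-5-bromo-4-methoxyphenyl]chromane | COc1cc(OCc2ccccc2)c([C@@H]2COc3cc(OCc4ccccc4)ccc3C2)cc1Br | intermediate
17 | {4-(benzyloxy)-5-[(3R)-7-(benzyloxy)chroman-3-yl]-2-methoxyphenyl}lithium | COc1cc(OCc2ccccc2)c([C@@H]2COc3cc(OCc4ccccc4)ccc3C2)cc1[Li] | intermediate
18 | sodium 5-(benzyloxy)-2-formylphenolate | [Na+].[O-]c1cc(OCc2ccccc2)ccc1C=O | intermediate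
19 | {4-(benzyloxy)-5-[(3R)-7-(benzyloxy)chroman-3-yl]-2-methoxyphenyl}[4-(benzyloxy)-2-hydroxyphenyl]methanol (both carbinol epimers) | COc1cc(OCc2ccccc2)c([C@@H]2COc3cc(OCc4ccccc4)ccc3C2)cc1C(O)c1ccc(OCc2ccccc2)cc1O | intermediate
20 | 2,6-dimethoxyphenol | COc1cccc(OC)c1O | starting material
21 | 2-(benzyloxy)-1,3-dimethoxybenzene | COc1cccc(OC)c1OCc1ccccc1 | intermediate
22 | 3-(benzyloxy)-1-bromo-2,4-dimethoxybenzene | COc1ccc(Br)c(OC)c1OCc1ccccc1 | intermediate
23 | [3-(benzyloxy)-2,4-dimethoxyphenyl]lithium | COc1ccc([Li])c(OC)c1OCc1ccccc1 | intermediate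
24 | 2-[3-(benzyloxy)-2,4-dimethoxyphenyl]ethan-1-ol | COc1ccc(CCO)c(OC)c1OCc1ccccc1 | intermediate
25 | 2-[3-(benzyloxy)-2,4-dimethoxyphenyl]acetaldehyde | COc1ccc(CC=O)c(OC)c1OCc1ccccc1 | intermediate
26 | 3-(benzyloxy)-6-({4-(benzyloxy)-5-[(3R)-7-(benzyloxy)chroman-3-yl]-2-methoxyphenyl}methylidene)cyclohexa-2,4-dien-1-one (o-quinone methide) | COc1cc(OCc2ccccc2)c([C@@H]2COc3cc(OCc4ccccc4)ccc3C2)cc1C=C1C=CC(OCc2ccccc2)=CC1=O | intermediate
27 | (2R)-1-{(E)-2-[3-(benzyloxy)-2,4-dimethoxyphenyl]ethenyl}-2-{diphenyl[(trimethylsilyl)oxy]methyl}pyrrolidine (enamine of 25 with the catalyst) | COc1ccc(/C=C/N2CCC[C@@H]2C(c2ccccc2)(c2ccccc2)O[Si](C)(C)C)c(OC)c1OCc1ccccc1 | intermediate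
28 | (3R,4S)-7-(benzyloxy)-4-{4-(benzyloxy)-5-[(3R)-7-(benzyloxy)chroman-3-yl]-2-methoxyphenyl}-3-[3-(benzyloxy)-2,4-dimethoxyphenyl]chroman-2-ol (anomeric mixture) | COc1cc(OCc2ccccc2)c([C@@H]2COc3cc(OCc4ccccc4)ccc3C2)cc1[C@@H]1c2ccc(OCc3ccccc3)cc2OC(O)[C@H]1c1ccc(OC)c(OCc2ccccc2)c1OC | intermediate
29 | (3R,4S)-7-(benzyloxy)-4-{4-(benzyloxy)-5-[(3R)-7-(benzyloxy)chroman-3-yl]-2-methoxyphenyl}-3-[3-(benzyloxy)-2,4-dimethoxyphenyl]chromane | COc1cc(OCc2ccccc2)c([C@@H]2COc3cc(OCc4ccccc4)ccc3C2)cc1[C@@H]1c2ccc(OCc3ccccc3)cc2OC[C@H]1c1ccc(OC)c(OCc2ccccc2)c1OC | intermediate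
30 | (3R,4S)-4-{4-hydroxy-5-[(3R)-7-hydroxychroman-3-yl]-2-methoxyphenyl}-3-(3-hydroxy-2,4-dimethoxyphenyl)chroman-7-ol | COc1cc(O)c([C@@H]2COc3cc(O)ccc3C2)cc1[C@@H]1c2ccc(O)cc2OC[C@H]1c1ccc(OC)c(O)c1OC | target

Total step count: 18. Longest linear sequence: 11 steps (1–4, 8–11, 16–18). The side branches are steps 5–7, which join at step 8, and steps 12–15, which join at step 16.

Steps most likely to fail

Step 16. The enamine may discriminate poorly between its faces when its α-substituent is an aryl group. Capture of the heavily stabilised methide may also be slow enough for self-condensation of the aldehyde or arene alkylation by the methide to compete. The fallback sets out from 25 and 19 and returns at 28. Aldehyde 25 is condensed with benzyl carbamate (PPTS cat., toluene, 4 Å MS, 80 °C) to the (E)-enecarbamate F1. A BINOL-derived chiral phosphoric acid of the 3,3'-bis(2,4,6-triisopropylphenyl) type, in the enantiomer that serves the 3'R,4'S series, then catalyses the [4+2] cycloaddition of F1 with the methide that the same acid generates from 19. This is a known Brønsted-acid mode in which the phosphate binds the methide carbonyl and the carbamate N–H, and it should give the 2'-(benzyloxycarbonylamino)chroman F2. Mild aqueous acid (PPTS, wet acetone/THF) hydrolyses the N,O-aminal to lactol 28. Because the isoflavan centre is already fixed, a minor facial isomer from either variant is a diastereomer and can be removed by chromatography.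

Step 11. Addition of the aryllithium to the electron-rich, phenolate-deactivated aldehyde may be incomplete, with protonation of the aryllithium taking over. The carbinol may also ionise during isolation, so triethylamine-deactivated silica or direct use is planned. The fallback sets out from 8 and 16 and returns at 19. Aldehyde 8 is silylated (TBSCl, imidazole, DMF) to the silyl ether F3. Aryllithium 17, made from 16 as before, adds to this fully electrophilic aldehyde to give the mono-silylated carbinol F4, with the silyl group on the phenolic oxygen or, after migration, on the benzylic one. TBAF in THF at 0 °C then frees 19 under non-acidic conditions.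

Step 17. The oxocarbenium ion may lose H3' to give the 4H-chromene, which would scramble C3' on re-protonation, or it may be intercepted by an electron-rich ring before hydride transfer. Partial loss of benzyl ethers to the Lewis acid is also possible. The fallback sets out from 28 and returns at 29. NaBH4 (EtOH/THF, 0 °C) reduces the lactol through its open hydroxy-aldehyde form to the ring-opened phenol–primary alcohol F5. An intramolecular Mitsunobu etherification (PPh3, DIAD, THF), the closure already used for the isoflavan, then gives 29 without any cationic intermediate.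

Further compounds
F1 | step 16 | benzyl N-{(E)-2-[3-(benzyloxy)-2,4-dimethoxyphenyl]ethenyl}carbamate | COc1ccc(/C=C/NC(=O)OCc2ccccc2)c(OC)c1OCc1ccccc1
F2 | step 16 | benzyl N-[(3R,4S)-7-(benzyloxy)-4-{4-(benzyloxy)-5-[(3R)-7-(benzyloxy)chroman-3-yl]-2-methoxyphenyl}-3-[3-(benzyloxy)-2,4-dimethoxyphenyl]chroman-2-yl]carbamate (C2' mixture) | COc1cc(OCc2ccccc2)c([C@@H]2COc3cc(OCc4ccccc4)ccc3C2)cc1[C@@H]1c2ccc(OCc3ccccc3)cc2OC(NC(=O)OCc2ccccc2)[C@H]1c1ccc(OC)c(OCc2ccccc2)c1OC
F3 | step 11 | 4-(benzyloxy)-2-[(tert-butyldimethylsilyl)oxy]benzaldehyde | CC(C)(C)[Si](C)(C)Oc1cc(OCc2ccccc2)ccc1C=O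
F4 | step 11 | {4-(benzyloxy)-5-[(3R)-7-(benzyloxy)chroman-3-yl]-2-methoxyphenyl}{4-(benzyloxy)-2-[(tert-butyldimethylsilyl)oxy]phenyl}methanol (both carbinol epimers) | COc1cc(OCc2ccccc2)c([C@@H]2COc3cc(OCc4ccccc4)ccc3C2)cc1C(O)c1ccc(OCc2ccccc2)cc1O[Si](C)(C)C(C)(C)C
F5 | step 17 | 5-(benzyloxy)-2-[(1S,2R)-1-{4-(benzyloxy)-5-[(3R)-7-(benzyloxy)chroman-3-yl]-2-methoxyphenyl}-2-[3-(benzyloxy)-2,4-dimethoxyphenyl]-3-hydroxypropyl]phenol | COc1cc(OCc2ccccc2)c([C@@H]2COc3cc(OCc4ccccc4)ccc3C2)cc1[C@H](c1ccc(OCc2ccccc2)cc1O)[C@@H](CO)c1ccc(OC)c(OCc2ccccc2)c1OC
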